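The readings come from a simulation for an exercise; noise was put on by code.

At 5.00 h Wednesday's run had 30% of its charge in chains, so 70.0% of it was left outside them. Red and grey had to be reckoned from that leftover.

| flask | free monomer | initiator | remark | time |
|---|---|---|---|---|
| Wednesday's | 0.042 M (fed, over 1.0 h) | 0.32 mM | run made earlier |  |
| red | 0.063 M (fed, over 1.0 h) | 0.32 mM |  | 15 h |
| grey | 0.063 M (fed, over 1.0 h) | 0.080 mM |  | 15 h |

Wednesday's run (percent of the free monomer charged): time / h: monomer in chains / % = 0.417: 1; 0.667: 2; 1.00: 3; 1.33: 2; 2.50: 10; 3.00: 15; 5.00: 30

(readings scatter by 2 percentage points)

- the average divides the monomer in chains by the number of chains begun, living and dead together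
- the earlier runs do not show the number of chains; that part of a forecast is a guess
- percentages count the whole charge, also what has not yet gone in
- no earlier run changes the charge of initiator; that part of a forecast is a guess

- which of the two ends with the longer chains by the average number of monomer units in a chain (chains begun, living or dead) ("neither" if they lie within 10%) (red / grey / neither)
- average number of monomer units in a chain (chains begun, living or dead) at the end, red
- average number of monomer units in a chain (chains begun, living or dead) at the end, grey

I carried one quantity: the ceiling length, free monomer charged per initiator charged, 197 for red. It assumes that each initiator begins a chain, which is a guess here.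

length = ceiling length × share of the charge in chains

Time came first. By hand, more half-lives raise the share. I took uptake as pseudo-first-order and started the clock at mid-feed. The reading gave:

k = 0.0793 h⁻¹, half-life = 8.75 h

This is a reading and carries the scatter. The feed of 1.0 h is shorter than that half-life. Red's time held 1.66 half-lives, so its share was 68.3%.

Next came the monomer charge. By hand, it raises the ceiling in proportion and leaves a first-order share alone. Red's length came to:

197 × 68.3% = 134

Last came the initiator. Grey has a quarter of red's initiator, which lifts its ceiling to 787. I guessed that k fell in the same proportion, which gave a share of 25.0%:

787 × 25.0% = 197

The forecast also chose grey, but with 150 for red and 250 for grey, both above my figures: “Either way, less initiator gives fewer chains, and conversion falls less than fourfold, so grey ends longer.”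

The flask gave grey, with 123 for red and 192 for grey.

    free monomer + initiator → living end + monomer in chains (k = 16.8 L mol⁻¹ h⁻¹)
    free monomer + living end → monomer in chains + living end, rate k2*[living end]*[free monomer] (k = 361 L mol⁻¹ h⁻¹)
    free monomer → uncatalysed product (k = 0.0411 h⁻¹)

Red ended with 62.5% of its charge in chains, less than my share, with 25.9% as uncatalysed product and 0.13% of its initiator left. Its ceiling times that share is 123. The neighbouring flask was red with 0.16 M of free monomer, which raised the ceiling to 500. My unchanged share of 68.3% gave it 342. It ended with 64.7% in chains, 24.5% as uncatalysed product and 0% of its initiator left, and the flask gave 324.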